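**Retrosynthetic overview**
- The target is cut at the ether bond between C3 of one 7-hydroxy-6,8-dimethoxycoumarin and O7 of isofraxidin. That C3–O bond is made last, by O–H insertion of isofraxidin into a C3 carbenoid generated from 3-diazo-6,8-dimethoxy-3H-chromene-2,7-dione.
- The diazo compound comes from 3-acetamido-7-acetoxy-6,8-dimethoxycoumarin (hydrolysis, diazotisation, deprotonation), which comes from azlactone annulation of 2,4-dihydroxy-3,5-dimethoxybenzaldehyde with N-acetylglycine.
- Isofraxidin comes from the same aldehyde by Wittig olefination and lactonisation.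
- The aldehyde comes from syringaldehyde by ortho-bromination and copper-catalysed hydroxylation.
- Ring order: both benzene rings are bought (syringaldehyde), the two pyranone rings are closed separately (steps 3 and 4), and the ether bond joins the halves in step 6.

Assumption: the target has no stereocentre and no configurationally stable axis, so it is made as the single achiral compound drawn and no step needs stereocontrol.

**Route**

Step 1
Reactants: 1 syringaldehyde (4-hydroxy-3,5-dimethoxybenzaldehyde)
Product: 2 2-bromo-4-hydroxy-3,5-dimethoxybenzaldehyde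
Conditions: Br2 (1.05 equiv), NaOAc (1.1 equiv), AcOH, 15 °C to rt
Reagents that add atoms: bromine, BrBr
Why: Electrophilic aromatic bromination; the positions ortho to the phenol are blocked, so bromine enters the equivalent C2/C6 position (ortho to one methoxy group, para to the other), and one equivalent of buffered Br2 keeps dibromination and ipso attack at the formyl carbon low.

Step 2
Reactants: 2 2-bromo-4-hydroxy-3,5-dimethoxybenzaldehyde
Product: 3 2,4-dihydroxy-3,5-dimethoxybenzaldehyde
Conditions: Cu(acac)2 (5 mol%), N,N'-bis(4-hydroxy-2,6-dimethylphenyl)oxalamide (5 mol%), LiOH·H2O (4 equiv), DMSO/H2O 4:1, 80 °C, N2; then 2 M HCl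
Reagents that add atoms: lithium hydroxide, [Li+].[OH-]
Why: Ullmann-type copper-catalysed hydroxylation of an aryl bromide, helped by the ortho-formyl group; the aldehyde survives the base because the para-phenolate makes it a poor Cannizzaro substrate, as in the classical conversion of 5-bromovanillin into 5-hydroxyvanillin.

Step 3 (uses about half of 3)
Reactants: 3 2,4-dihydroxy-3,5-dimethoxybenzaldehyde; 4 ethyl (triphenylphosphoranylidene)acetate
Product: 7 isofraxidin (7-hydroxy-6,8-dimethoxy-2H-chromen-2-one), via E-cinnamate ester 5 (not isolated), via Z-cinnamate ester 6 (not isolated)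
Conditions: 4 (1.6 equiv), N,N-diethylaniline, reflux (215 °C), 4 h, N2
Reagents that add atoms: none
Why: Wittig olefination with a stabilised ylide gives cinnamate 5, which at 215 °C isomerises to 6 and lactonises with loss of ethanol; this is the standard one-pot coumarin synthesis and it tolerates free phenols.

Step 4 (uses the other half of 3)
Reactants: 3 2,4-dihydroxy-3,5-dimethoxybenzaldehyde; 8 N-acetylglycine
Product: 12 3-acetamido-6,8-dimethoxy-2-oxo-2H-chromen-7-yl acetate, via azlactone 9 (not isolated), via Z-arylidene azlactone 10 (not isolated), via E-arylidene azlactone 11 (not isolated)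
Conditions: NaOAc (3 equiv), Ac2O, 110 °C, 6 h; pour on ice, filter
Reagents that add atoms: acetic anhydride, CC(=O)OC(C)=O
Why: Erlenmeyer–Plöchl azlactone condensation (Ac2O converts 8 into azlactone 9, which condenses with the aldehyde), then acetate-mediated Z/E equilibration and acyl transfer from the azlactone carbonyl to the ortho-phenol close the pyranone with nitrogen already on C3, while the 4-OH is acetylated; this is the standard route to 3-acetamidocoumarins.

Step 5
Reactants: 12 3-acetamido-6,8-dimethoxy-2-oxo-2H-chromen-7-yl acetate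
Product: 15 3-diazo-6,8-dimethoxy-3H-chromene-2,7-dione (zwitterionic form: 3-diazonio-6,8-dimethoxy-2-oxo-2H-chromen-7-olate), via 3-aminocoumarin hydrochloride 13 (not isolated), via 3-diazonium chloride 14 (not isolated)
Conditions: conc. HCl/1,4-dioxane 2:1, 100 °C, 1 h; NaNO2 (1.1 equiv), 0 °C, 15 min; aq. NaOAc to pH 5–6, 0 °C, dark; CH2Cl2 extraction, used at once (small scale, blast shield)
Reagents that add atoms: sodium nitrite, [Na+].[O-]N=O
Why: Acid hydrolysis of the enamide and the aryl acetate, diazotisation of the 3-aminocoumarin (the sequence used to make 3-azido-7-hydroxycoumarin) and loss of the phenolic proton from the vinylogous para-hydroxy diazonium ion give the neutral quinone-diazide-type diazo compound, as with p-hydroxybenzenediazonium salts.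

Step 6
Reactants: 15 3-diazo-6,8-dimethoxy-3H-chromene-2,7-dione; 7 isofraxidin
Product: 17 3-[(6,8-dimethoxy-2-oxo-2H-chromen-7-yl)oxy]-7-hydroxy-6,8-dimethoxy-2H-chromen-2-one (target), via 3H-quinone methide tautomer 16 (not isolated)
Conditions: Rh2(esp)2 (2 mol%), 7 (3 equiv, excess recovered), DCE, 60 °C, 15 added over 4 h, dark
Reagents that add atoms: none
Why: Proposed new method: rhodium-carbenoid O–H insertion of a coumarin-derived vinylogous quinone diazide, a diazo class not yet used in carbene transfer; Rh2(esp)2 expels N2 from 15 to give a carbenoid best written as a Rh-bound 7-oxidocoumarin-3-yl cation (aromatisation makes C3 strongly electrophilic), the hindered but acidic 7-OH of 7 adds through oxygen to give an oxonium ylide, a 1,2-proton shift gives 16 and enolisation restores the aromatic hydroxycoumarin 17, so the C–O bond can form only at the diazo carbon and 15, which has no OH, cannot insert into itself; the closest known reaction type is Rh(II)-catalysed O–H insertion of α-diazo esters and p-quinone diazides into phenols and alcohols; slow addition and excess 7 hold back carbene oligomerisation and insertion into the product phenol; no stereocentre remains in 17.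

**Compound list**
1 | syringaldehyde (4-hydroxy-3,5-dimethoxybenzaldehyde) | COc1cc(C=O)cc(OC)c1O | starting material
2 | 2-bromo-4-hydroxy-3,5-dimethoxybenzaldehyde | COc1cc(C=O)c(Br)c(OC)c1O | intermediate
3 | 2,4-dihydroxy-3,5-dimethoxybenzaldehyde | COc1cc(C=O)c(O)c(OC)c1O | intermediate
4 | ethyl (triphenylphosphoranylidene)acetate | CCOC(=O)C=P(c1ccccc1)(c1ccccc1)c1ccccc1 | starting material
5 | ethyl (E)-3-(2,4-dihydroxy-3,5-dimethoxyphenyl)prop-2-enoate | CCOC(=O)/C=C/c1cc(OC)c(O)c(OC)c1O | intermediate (not isolated)
6 | ethyl (Z)-3-(2,4-dihydroxy-3,5-dimethoxyphenyl)prop-2-enoate | CCOC(=O)/C=C\c1cc(OC)c(O)c(OC)c1O | intermediate (not isolated)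
7 | isofraxidin (7-hydroxy-6,8-dimethoxy-2H-chromen-2-one) | COc1cc2ccc(=O)oc2c(OC)c1O | intermediate
8 | N-acetylglycine | CC(=O)NCC(=O)O | starting material
9 | 2-methyl-1,3-oxazol-5(4H)-one | CC1=NCC(=O)O1 | intermediate (not isolated)
10 | (Z)-4-(4-acetoxy-2-hydroxy-3,5-dimethoxybenzylidene)-2-methyl-1,3-oxazol-5(4H)-one (aryl cis to N) | CC1=N/C(=C\c2cc(OC)c(OC(C)=O)c(OC)c2O)C(=O)O1 | intermediate (not isolated)
11 | (E)-4-(4-acetoxy-2-hydroxy-3,5-dimethoxybenzylidene)-2-methyl-1,3-oxazol-5(4H)-one (aryl cis to C=O) | CC1=N/C(=C/c2cc(OC)c(OC(C)=O)c(OC)c2O)C(=O)O1 | intermediate (not isolated)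
12 | 3-acetamido-6,8-dimethoxy-2-oxo-2H-chromen-7-yl acetate | COc1cc2cc(NC(C)=O)c(=O)oc2c(OC)c1OC(C)=O | intermediate
13 | 3-amino-7-hydroxy-6,8-dimethoxy-2H-chromen-2-one hydrochloride | COc1cc2cc(N)c(=O)oc2c(OC)c1O.Cl | intermediate (not isolated)
14 | 7-hydroxy-6,8-dimethoxy-2-oxo-2H-chromene-3-diazonium chloride | COc1cc2cc([N+]#N)c(=O)oc2c(OC)c1O.[Cl-] | intermediate (not isolated)
15 | 3-diazo-6,8-dimethoxy-3H-chromene-2,7-dione | COC1=CC2=CC(=[N+]=[N-])C(=O)OC2=C(OC)C1=O | intermediate
16 | 3-[(6,8-dimethoxy-2-oxo-2H-chromen-7-yl)oxy]-6,8-dimethoxy-3H-chromene-2,7-dione (racemic at C3, transient) | COC1=CC2=CC(Oc3c(OC)cc4ccc(=O)oc4c3OC)C(=O)OC2=C(OC)C1=O | intermediate (not isolated)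
17 | 3-[(6,8-dimethoxy-2-oxo-2H-chromen-7-yl)oxy]-7-hydroxy-6,8-dimethoxy-2H-chromen-2-one | COc1cc2cc(Oc3c(OC)cc4ccc(=O)oc4c3OC)c(=O)oc2c(OC)c1O | target

**Totals**
Total steps: 6. Longest linear sequence: 5 (steps 1, 2, 4, 5, 6); the isofraxidin branch is steps 1, 2, 3.

**Three steps most likely to fail**

Step 6 (proposed new step). Risks are a sluggish carbenoid formation from the stabilised diazo compound, oligomerisation of 15 through its quinoid oxygen, C-attack at C3 of 7 and a second insertion into the product phenol. The fallback is known chemistry; it sets out from 7 (with aldehyde 3) and comes back at 17. Isofraxidin 7 is O-alkylated with tert-butyl bromoacetate (K2CO3, acetone, reflux) to tert-butyl 2-[(6,8-dimethoxy-2-oxo-2H-chromen-7-yl)oxy]acetate F1. TFA in CH2Cl2 gives 2-[(6,8-dimethoxy-2-oxo-2H-chromen-7-yl)oxy]acetic acid F2. Perkin condensation of F2 with aldehyde 3 (Ac2O, Et3N, 120 °C) builds the second pyranone ring with the aryloxy group on C3 and gives 3-[(6,8-dimethoxy-2-oxo-2H-chromen-7-yl)oxy]-6,8-dimethoxy-2-oxo-2H-chromen-7-yl acetate F3. HCl in MeOH at 50 °C removes the acetate to give 17.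

Step 5. Risks are air oxidation of the aminophenol, over-hydrolysis of the enamine to the 3-hydroxycoumarin, and loss of the neutral diazo compound during aqueous isolation. The fallback sets out from 12 and comes back at 15, which is then not isolated. Compound 12 is deacetylated with HCl in MeOH and the amine hydrochloride 13 is filtered off as a solid. Anhydrous diazotisation (t-BuONO, HBF4·OEt2, MeCN, −10 °C, then Et2O) precipitates 7-hydroxy-6,8-dimethoxy-2-oxo-2H-chromene-3-diazonium tetrafluoroborate F4, which is stored as the salt. Just before step 6 it is stirred with solid NaHCO3 in CH2Cl2 containing 5% MeCN, and the filtered solution of 15 is fed directly to the rhodium catalyst and 7.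

Step 2. Risks are slow coupling at the doubly ortho-substituted bromide, protodebromination and base damage to the aldehyde. The fallback sets out from 2 and comes back at 3. Miyaura borylation of 2 (B2pin2, Pd(OAc)2/SPhos, KOAc, dioxane, 90 °C) gives 4-hydroxy-3,5-dimethoxy-2-(4,4,5,5-tetramethyl-1,3,2-dioxaborolan-2-yl)benzaldehyde F5. Oxidation of the C–B bond with N-methylmorpholine N-oxide (THF, 50 °C, aqueous work-up) gives 3; this oxidant is chosen because it does not trigger Dakin cleavage of the aldehyde.

**Further compounds**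
F1 | step 6 | tert-butyl 2-[(6,8-dimethoxy-2-oxo-2H-chromen-7-yl)oxy]acetate | COc1cc2ccc(=O)oc2c(OC)c1OCC(=O)OC(C)(C)C
F2 | step 6 | 2-[(6,8-dimethoxy-2-oxo-2H-chromen-7-yl)oxy]acetic acid | COc1cc2ccc(=O)oc2c(OC)c1OCC(=O)O
F3 | step 6 | 3-[(6,8-dimethoxy-2-oxo-2H-chromen-7-yl)oxy]-6,8-dimethoxy-2-oxo-2H-chromen-7-yl acetate | COc1cc2cc(Oc3c(OC)cc4ccc(=O)oc4c3OC)c(=O)oc2c(OC)c1OC(C)=O
F4 | step 5 | 7-hydroxy-6,8-dimethoxy-2-oxo-2H-chromene-3-diazonium tetrafluoroborate | COc1cc2cc([N+]#N)c(=O)oc2c(OC)c1O.F[B-](F)(F)F
F5 | step 2 | 4-hydroxy-3,5-dimethoxy-2-(4,4,5,5-tetramethyl-1,3,2-dioxaborolan-2-yl)benzaldehyde | COc1cc(C=O)c(B2OC(C)(C)C(C)(C)O2)c(OC)c1O
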